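The earlier runs and the new flask come from a simulation on assumed constants; scatter was added.

At 1.5 h, Thursday's flask, charged with 0.020 M of J, stands past its own last reading at 20.0 min and past Monday's at 60.0 min, so we bracket the answer by hand.

| flask | J | remark | time |
|---|---|---|---|
| Thursday's | 0.020 M | the very flask that is asked about, followed so far |  |
| Monday's | 0.040 M | run made earlier |  |
| flask | 0.020 M |  | 1.5 h |

| run | time / min | D / % | E / % | J / % |
|---|---|---|---|---|
| Thursday's | 1.33 | 0 | 5 | 56 |
| Thursday's | 2.50 | 1 | 13 | 38 |
| Thursday's | 5.00 | 3 | 13 | 20 |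
| Thursday's | 10.0 | 8 | 15 | 10 |
| Thursday's | 20.0 | 19 | 19 | 6 |
| Monday's | 6.00 | 5 | 11 | 16 |
| Monday's | 15.0 | 15 | 15 | 8 |
| Monday's | 30.0 | 26 | 17 | 7 |
| Monday's | 50.0 | 42 | 14 | 5 |
| Monday's | 60.0 | 50 | 9 | 4 |

(scatter of a reading: 2 percentage points)

- the numbers in the tables scatter with a standard deviation of 2 percentage points

1. concentration of D at 1.5 h, in M
2. concentration of E at 1.5 h, in M
3. concentration of J at 1.5 h, in M

In percent of the charge the two runs lie on one curve: Thursday's D of 19% at 20.0 min falls between Monday's 15% at 15.0 min and 26% at 30.0 min. So we read Monday's percentages for Thursday's flask. D rises from reading to reading, so Monday's last value gives a floor of 0.0100 M. Monday's slope from 30.0 min to 60.0 min, continued in a straight line, gives an estimated ceiling of 0.0148 M, which holds provided the rise does not steepen.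

To tighten this, call the pool whatever of the charge is not yet D. We read 0.0131 min⁻¹ as the drain constant λ, the apparent first-order constant of the pool: the logarithm of its ratio at two readings, divided by the time between them. Monday's earlier stretch reads a smaller 0.00924 min⁻¹, which raises the floor to an estimated 0.0124 M, provided the pool drains no slower than that after Monday's last reading. With λ the pool of Thursday's flask reaches an estimated 33.8% at 1.5 h, so we commit to c_D = 0.0132 M. Taking the shares of the pool at 30.0 min, where the readings stand higher above the scatter, we get c_E = 0.00155 M and c_J = 6.39 × 10⁻⁴ M.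

The forecast, reasoning that “the kinetics look first order”, gives 0.0134 M of D, inside the bracket, with 0.0015 M of E and 6.000 × 10⁻⁴ M of J.

The flask gives c_D = 0.0128 M, inside the bracket, with c_E = 0.00159 M and c_J = 6.98 × 10⁻⁴ M, which is 1.16 times the forecast's J.

    J ⇌ L (K = 7.00, k = 0.340 min⁻¹)
    J ⇌ E (K = 1.70, k = 0.0740 min⁻¹)
    J → Z (k = 0.0150 min⁻¹)
    Z → D (k = 0.0440 min⁻¹)
    L → D (k = 0.0150 min⁻¹)

The pool of Thursday's flask held L, a species outside the readings, at 22.9% of the charge at 1.50 h, against 3.49% of J. Now take λ to a reading of the same flask at 40 min: it carries the pool from Monday's 74.0% at 30.0 min to 64.9%, which means c_D = 0.00702 M, and that reading held 0.00721 M.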